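## Retrosynthetic overview
1. The target comes from a protected bis(maleic anhydride) by oxidising a silyl-masked carbinol to the ketone and then removing a tert-butyl ether with acid.
2. Rings A and B are formed together in one late operation from the two internal alkynes of an acyclic 1,5-diyne, each C≡C taking up two CO2. No ring exists before that point.
3. The bond from the stereocentre to ring B comes from a stereoretentive boron-to-carbon 1,2-shift (Zweifel-type bromovinylation). Elimination to the acetylide and extension with (R)-epoxyhexane follow.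
4. Key step: the secondary boronic ester is assembled from pentylmagnesium bromide, a vinylboronate and a bromoalkyne. A palladium-induced enantioselective 1,2-boronate shift makes the other two C–C bonds at the stereocentre and sets its R configuration.
5. The bromoalkyne comes from tert-butyl propargyl ether.

Assumption: the single stereocentre is R (ring B carbon > CH2 to ring A > pentyl > H), and the product is delivered as the open hydroxymethyl anhydride drawn, not as its butenolide-acid isomer.

Labels: ring A is the anhydride bearing CH2OH and ring B is the anhydride bearing the 2-oxohexyl group. L is 1,1'-bis[bis(4-methoxy-3,5-dimethylphenyl)phosphino]-2,2'-bis[(dimethylamino)(phenyl)methyl]ferrocene (MandyPhos type). Both antipodes are sold. The one that gives (R)-6 is fixed in a pilot run by oxidising an aliquot to the carbinol and running a Mosher analysis.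

## Route

Step 1
Reactants: 1 3-(tert-butoxy)prop-1-yne
Product: 2 1-bromo-3-(tert-butoxy)prop-1-yne
Conditions: NBS (1.1 equiv), AgNO3 (10 mol %), acetone, rt
Reagents that add atoms: N-bromosuccinimide, O=C1CCC(=O)N1Br
Why: Silver-catalysed electrophilic bromination of a terminal alkyne (silver acetylide plus NBS) is general for propargyl ethers, touches nothing else and forms no stereocentre.

Step 2
Reactants: 2 1-bromo-3-(tert-butoxy)prop-1-yne; 3 vinylboronic acid pinacol ester; 4 pentylmagnesium bromide
Product: 6 2-[(5R)-1-(tert-butoxy)dec-2-yn-5-yl]-4,4,5,5-tetramethyl-1,3,2-dioxaborolane, via ethenyl(pentyl)boronate complex 5 (not isolated)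
Conditions: 3 + 4, THF, 0 °C → rt; then NaOSO2CF3 (2 equiv), Pd(OAc)2 (3 mol %), L (3.6 mol %), 2, THF/DMSO, 40 °C
Reagents that add atoms: none
Why: Proposed new method: an enantioselective palladium-catalysed conjunctive cross-coupling in which a 1-bromoalkyne replaces the usual aryl or alkenyl electrophile, where zerovalent palladium inserts into the C(sp)–Br bond, sodium triflate strips bromide, the cationic alkynyl complex of divalent palladium binds one face of the vinyl group of 5 inside the chiral diphosphine pocket and triggers the anti 1,2-shift of pentyl from boron to the α-carbon (this sets the R centre), and fast C(sp3)–C(sp) reductive elimination from the wide-bite-angle complex outruns β-hydride elimination and direct Suzuki-type transfer; the closest known reaction type is the conjunctive cross-coupling of vinylboron ate complexes with aryl and alkenyl halides or triflates.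

Step 3
Reactants: 6 2-[(5R)-1-(tert-butoxy)dec-2-yn-5-yl]-4,4,5,5-tetramethyl-1,3,2-dioxaborolane; 7 vinyl bromide
Product: 11 (3R)-2-bromo-7-(tert-butoxy)-3-pentylhept-1-en-5-yne, via 1-bromovinyllithium 8 (not isolated), via bromovinyl boronate complex 9 (not isolated), via β-iodoalkyl boronic ester 10 (not isolated)
Conditions: 7 (4 equiv), LiN(iPr)2 (4 equiv), THF/Et2O, −95 °C; I2, then NaOMe/MeOH, −78 °C → rt
Reagents that add atoms: none
Why: In this Zweifel-type olefination, 1-bromovinyllithium generated in the presence of 6 gives boronate 9, iodine activates its alkene so that the secondary alkyl group undergoes a stereoretentive 1,2-shift from boron to carbon, and methoxide-induced elimination of boron and iodine leaves the 2-bromoalkene with the R centre intact.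

Step 4
Reactants: 11 (3R)-2-bromo-7-(tert-butoxy)-3-pentylhept-1-en-5-yne; 12 (R)-1,2-epoxyhexane
Product: 15 (5R,9R)-1-(tert-butoxy)-5-pentyl-9-[(triethylsilyl)oxy]trideca-2,6-diyne, via lithium acetylide 13 (not isolated), via lithium alkoxide 14 (not isolated)
Conditions: LiN(iPr)2 (2.1 equiv), THF, −78 → 0 °C; 12, DMPU, 0 °C → rt; Et3SiCl, 0 °C
Reagents that add atoms: chlorotriethylsilane, CC[Si](Cl)(CC)CC
Why: Anti 1,2-elimination of HBr from the 2-bromo-1-alkene gives the acetylide directly, which opens the epoxide at its CH2 (SN2, so the temporary carbinol centre keeps the R configuration of 12) before the alkoxide is silylated in the same flask, and the enantiopure epoxide also turns any minor enantiomer from step 2 into a diastereomer that can be measured and removed.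

Step 5
Reactants: 15 (5R,9R)-1-(tert-butoxy)-5-pentyl-9-[(triethylsilyl)oxy]trideca-2,6-diyne
Product: 17 3-[(2R)-1-{4-[(tert-butoxy)methyl]-2,5-dioxo-2,5-dihydrofuran-3-yl}heptan-2-yl]-4-[(2R)-2-(triethylsilyloxy)hexyl]furan-2,5-dione, via bis(maleic acid) 16 (not isolated)
Conditions: CO2 (1 atm), Ni(acac)2 (20 mol %), 2,2'-bipyridine (20 mol %), Zn powder, MgBr2, 4 Å MS, DMF, rt; cold 1 M HCl (brief); toluene azeotrope
Reagents that add atoms: carbon dioxide, O=C=O
Why: In this nickel-catalysed reductive double carboxylation of internal alkynes, zerovalent nickel couples alkyne and CO2 to an oxanickelacyclopentenone, zinc reduces it and MgBr2 assists insertion of the second CO2 into the Ni–C(vinyl) bond, so both carboxyls arrive cis, each dialkylmaleic acid closes to its anhydride on acidification (rings A and B together), the regiochemistry of the first insertion is irrelevant and the base-free medium leaves the stereocentre alone.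

Step 6
Reactants: 17 3-[(2R)-1-{4-[(tert-butoxy)methyl]-2,5-dioxo-2,5-dihydrofuran-3-yl}heptan-2-yl]-4-[(2R)-2-(triethylsilyloxy)hexyl]furan-2,5-dione
Product: 19 3-[(2R)-1-{4-[(tert-butoxy)methyl]-2,5-dioxo-2,5-dihydrofuran-3-yl}heptan-2-yl]-4-(2-oxohexyl)furan-2,5-dione, via free carbinol 18 (not isolated)
Conditions: CrO3, H2SO4, H2O, acetone, 0 °C, 30 min; iPrOH quench; toluene azeotrope
Reagents that add atoms: none
Why: In this Jones oxidation the aqueous acid strips the labile triethylsilyl ether within minutes and chromic acid oxidises the freed secondary alcohol before it can settle as a lactone, while the tert-butyl ether and the electron-poor ring alkenes are inert at 0 °C and the temporary carbinol centre is erased.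

Step 7
Reactants: 19 3-[(2R)-1-{4-[(tert-butoxy)methyl]-2,5-dioxo-2,5-dihydrofuran-3-yl}heptan-2-yl]-4-(2-oxohexyl)furan-2,5-dione
Product: 20 3-[(2R)-1-[4-(hydroxymethyl)-2,5-dioxo-2,5-dihydrofuran-3-yl]heptan-2-yl]-4-(2-oxohexyl)furan-2,5-dione
Conditions: CF3CO2H/CH2Cl2 (1:2), 0 °C → rt; evaporate; MeCN/H2O, rt (cleaves any trifluoroacetate); toluene azeotrope
Reagents that add atoms: none
Why: Acidolysis of the tert-butyl ether (loss of the tert-butyl cation as isobutene) frees the primary alcohol without any base, so the acidic C–H at the stereocentre next to ring B cannot epimerise and both anhydrides stay closed.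

## Compound list
1 | 3-(tert-butoxy)prop-1-yne (tert-butyl propargyl ether) | C#CCOC(C)(C)C | starting material
2 | 1-bromo-3-(tert-butoxy)prop-1-yne | BrC#CCOC(C)(C)C | intermediate
3 | vinylboronic acid pinacol ester (2-ethenyl-4,4,5,5-tetramethyl-1,3,2-dioxaborolane) | C=CB1OC(C)(C)C(C)(C)O1 | starting material
4 | pentylmagnesium bromide | CCCCC[Mg]Br | starting material
5 | bromomagnesium ethenyl(pentyl)(pinacolato)borate | CCCCC[B-]1(C=C)OC(C)(C)C(C)(C)O1.[Mg+]Br | intermediate
6 | 2-[(5R)-1-(tert-butoxy)dec-2-yn-5-yl]-4,4,5,5-tetramethyl-1,3,2-dioxaborolane | CCCCC[C@H](CC#CCOC(C)(C)C)B1OC(C)(C)C(C)(C)O1 | intermediate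
7 | vinyl bromide (bromoethene) | C=CBr | starting material
8 | 1-bromovinyllithium | [Li]C(Br)=C | intermediate
9 | lithium (1-bromoethenyl)[(5R)-1-(tert-butoxy)dec-2-yn-5-yl](pinacolato)borate | [Li+].CCCCC[C@H](CC#CCOC(C)(C)C)[B-]1(C(Br)=C)OC(C)(C)C(C)(C)O1 | intermediate
10 | 2-[(3R)-2-bromo-7-(tert-butoxy)-1-iodo-3-pentylhept-5-yn-2-yl]-4,4,5,5-tetramethyl-1,3,2-dioxaborolane (C2 epimers) | CCCCC[C@H](CC#CCOC(C)(C)C)C(Br)(CI)B1OC(C)(C)C(C)(C)O1 | intermediate
11 | (3R)-2-bromo-7-(tert-butoxy)-3-pentylhept-1-en-5-yne | CCCCC[C@H](CC#CCOC(C)(C)C)C(Br)=C | intermediate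
12 | (R)-1,2-epoxyhexane [(2R)-2-butyloxirane] | CCCC[C@@H]1CO1 | starting material
13 | lithium acetylide of (3R)-7-(tert-butoxy)-3-pentylhepta-1,5-diyne | CCCCC[C@H](CC#CCOC(C)(C)C)C#C[Li] | intermediate
14 | lithium (5R,9R)-13-(tert-butoxy)-9-pentyltrideca-7,11-diyn-5-olate | [Li+].CCCCC[C@H](CC#CCOC(C)(C)C)C#CC[C@H]([O-])CCCC | intermediate
15 | (5R,9R)-1-(tert-butoxy)-5-pentyl-9-[(triethylsilyl)oxy]trideca-2,6-diyne | CCCCC[C@H](CC#CCOC(C)(C)C)C#CC[C@H](O[Si](CC)(CC)CC)CCCC | intermediate
16 | bis(maleic acid) of 15: two CO2H added cis to each alkyne, both C=C Z, both sp3 centres unchanged | CCCCC[C@H](C/C(C(O)=O)=C(\COC(C)(C)C)C(O)=O)/C(C(O)=O)=C(\C[C@H](O[Si](CC)(CC)CC)CCCC)C(O)=O | intermediate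
17 | 3-[(2R)-1-{4-[(tert-butoxy)methyl]-2,5-dioxo-2,5-dihydrofuran-3-yl}heptan-2-yl]-4-[(2R)-2-(triethylsilyloxy)hexyl]furan-2,5-dione | CCCCC[C@H](CC1=C(COC(C)(C)C)C(=O)OC1=O)C1=C(C[C@H](O[Si](CC)(CC)CC)CCCC)C(=O)OC1=O | intermediate
18 | 3-[(2R)-1-{4-[(tert-butoxy)methyl]-2,5-dioxo-2,5-dihydrofuran-3-yl}heptan-2-yl]-4-[(2R)-2-hydroxyhexyl]furan-2,5-dione | CCCCC[C@H](CC1=C(COC(C)(C)C)C(=O)OC1=O)C1=C(C[C@H](O)CCCC)C(=O)OC1=O | intermediate
19 | 3-[(2R)-1-{4-[(tert-butoxy)methyl]-2,5-dioxo-2,5-dihydrofuran-3-yl}heptan-2-yl]-4-(2-oxohexyl)furan-2,5-dione | CCCCC[C@H](CC1=C(COC(C)(C)C)C(=O)OC1=O)C1=C(CC(=O)CCCC)C(=O)OC1=O | intermediate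
20 | 3-[(2R)-1-[4-(hydroxymethyl)-2,5-dioxo-2,5-dihydrofuran-3-yl]heptan-2-yl]-4-(2-oxohexyl)furan-2,5-dione (CNP0537712.2) | CCCCC[C@H](CC1=C(CO)C(=O)OC1=O)C1=C(CC(=O)CCCC)C(=O)OC1=O | target

## Step count and risks
Total step count: 7.
Longest linear sequence: 7 steps (1 → 2 → 6 → 11 → 15 → 17 → 19 → 20).

**Step 2 (the new reaction).**
- Risks: the alkynylpalladium species may couple directly with the vinyl group to give an enyne. The bromoalkyne may homocouple. The enantiomer ratio may be lower than with aryl electrophiles.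
- Fallback: known lithiation–borylation chemistry, setting out from 1 and coming back at 6.
- Hexan-1-ol and iPr2NCOCl give hexyl N,N-diisopropylcarbamate F1.
- Compound 1 is lithiated with nBuLi and treated with ICH2B(pin). After the 1,2-shift of the alkynyl group this gives 2-[4-(tert-butoxy)but-2-yn-1-yl]-4,4,5,5-tetramethyl-1,3,2-dioxaborolane F2.
- sBuLi/(−)-sparteine (Et2O, −78 °C) removes the pro-S hydrogen of F1 to give (S)-1-lithiohexyl N,N-diisopropylcarbamate F3.
- F3 captures F2 with retention as the lithium boronate complex F4.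
- MgBr2·OEt2 and warming drive the invertive 1,2-shift with loss of the carbamate and give 6 as the R enantiomer.

**Step 4.**
- Risks: the epoxide opening may be sluggish in the amine-laden medium, where BF3 activation cannot be used. Any excess amide base may also isomerise the propargylic positions.
- Fallback: it sets out from 6 and comes back at 13, replacing the bromovinylation and elimination by formyl homologation and a Corey–Fuchs sequence.
- LiCHCl2 (−100 °C) adds to 6, and the Matteson 1,2-shift gives 2-[(2R)-6-(tert-butoxy)-1-chloro-2-pentylhex-4-yn-1-yl]-4,4,5,5-tetramethyl-1,3,2-dioxaborolane F5.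
- NaBO3·4H2O converts F5 into (2R)-6-(tert-butoxy)-2-pentylhex-4-ynal F6.
- CBr4/PPh3 gives (3R)-1,1-dibromo-7-(tert-butoxy)-3-pentylhept-1-en-5-yne F7.
- nBuLi (2 equiv) gives amine-free 13. This opens 12 under BF3·OEt2 assistance at −78 °C and is then silylated to 15.

**Step 5.**
- Risks: the α-branched alkyne of ring B may stop after one carboxylation. The twofold reaction may stay incomplete. Nickel may oligomerise the diyne.
- Fallback: it sets out from 15 and comes back at 17.
- Ru3(CO)12-catalysed cocyclisation of each alkyne with phenyl isocyanate and CO (1 atm, mesitylene, 130 °C) gives 3-[(2R)-1-{4-[(tert-butoxy)methyl]-2,5-dioxo-1-phenyl-2,5-dihydro-1H-pyrrol-3-yl}heptan-2-yl]-1-phenyl-4-[(2R)-2-(triethylsilyloxy)hexyl]-1H-pyrrole-2,5-dione F8.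
- Aqueous KOH in THF/MeOH followed by HCl converts both imides into the anhydrides of 17.
- Any desilylated material is 18, which step 6 oxidises all the same.
- The enantiomer ratio must be rechecked after the basic hydrolysis.

## Further compounds
F1 | step 2 | hexyl N,N-diisopropylcarbamate | CCCCCCOC(=O)N(C(C)C)C(C)C
F2 | step 2 | 2-[4-(tert-butoxy)but-2-yn-1-yl]-4,4,5,5-tetramethyl-1,3,2-dioxaborolane | CC(C)(C)OCC#CCB1OC(C)(C)C(C)(C)O1
F3 | step 2 | (S)-1-lithiohexyl N,N-diisopropylcarbamate | CCCCC[C@H]([Li])OC(=O)N(C(C)C)C(C)C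
F4 | step 2 | lithium [4-(tert-butoxy)but-2-yn-1-yl][(1S)-1-(diisopropylcarbamoyloxy)hexyl](pinacolato)borate | [Li+].CCCCC[C@@H](OC(=O)N(C(C)C)C(C)C)[B-]1(CC#CCOC(C)(C)C)OC(C)(C)C(C)(C)O1
F5 | step 4 | 2-[(2R)-6-(tert-butoxy)-1-chloro-2-pentylhex-4-yn-1-yl]-4,4,5,5-tetramethyl-1,3,2-dioxaborolane | CCCCC[C@H](CC#CCOC(C)(C)C)C(Cl)B1OC(C)(C)C(C)(C)O1
F6 | step 4 | (2R)-6-(tert-butoxy)-2-pentylhex-4-ynal | CCCCC[C@H](CC#CCOC(C)(C)C)C=O
F7 | step 4 | (3R)-1,1-dibromo-7-(tert-butoxy)-3-pentylhept-1-en-5-yne | CCCCC[C@H](CC#CCOC(C)(C)C)C=C(Br)Br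
F8 | step 5 | 3-[(2R)-1-{4-[(tert-butoxy)methyl]-2,5-dioxo-1-phenyl-2,5-dihydro-1H-pyrrol-3-yl}heptan-2-yl]-1-phenyl-4-[(2R)-2-(triethylsilyloxy)hexyl]-1H-pyrrole-2,5-dione | CCCCC[C@H](CC1=C(COC(C)(C)C)C(=O)N(c2ccccc2)C1=O)C1=C(C[C@H](O[Si](CC)(CC)CC)CCCC)C(=O)N(c2ccccc2)C1=O
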